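## Retrosynthetic overview
1. The last bond broken is O–Si at C15, which releases the primary allylic alcohol of the target from its silyl ether.
2. The key disconnection is the C7–O(acetyl) bond. Acetate attacks a 7α-oxysulfonium ion by SN2, so the equatorial 7β-acetate comes from the axial 7α-alcohol with inversion.
3. The 7α-alcohol goes back to the allylic C7–H bond of the 8(17)-ene (SeO2 ene/[2,3] oxidation, α-face selective).
4. The masked substrate goes back to (+)-isocupressic acid by O-methylation at C19 and O-silylation at C15.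
5. No ring is built. Rings A and B (trans-decalin), C4, C5, C9, C10 and the 13E olefin are carried unchanged from the starting acid.

Assumption: (+)-isocupressic acid (CAS 1909-91-7) is taken as a purchasable enantiopure chiral-pool compound (a catalogue natural product, also extracted in bulk from Pinus ponderosa needles); everything else is a bulk reagent.

## Route

Step 1
Reactants: 1 (+)-isocupressic acid
Product: 3 methyl (13E)-15-(tert-butyldimethylsilyloxy)labda-8(17),13-dien-19-oate, via methyl isocupressate 2 (not isolated)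
Conditions: K2CO3 (3 equiv), MeI (1.1 equiv), DMF, rt, 3 h; then imidazole (1.5 equiv), TBSCl (1.3 equiv), rt, 2 h (one pot)
Reagents that add atoms: iodomethane CI; tert-butyldimethylsilyl chloride CC(C)(C)[Si](C)(C)Cl
Why: SN2 O-alkylation of the carboxylate avoids the hindered axial C19 acyl carbon, and the only free hydroxyl (primary, allylic) is then silylated in the same DMF solution without touching any stereocentre (carboxylate alkylation, then imidazole-promoted silylation).

Step 2
Reactants: 3 methyl (13E)-15-(tert-butyldimethylsilyloxy)labda-8(17),13-dien-19-oate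
Product: 4 methyl (13E)-15-(tert-butyldimethylsilyloxy)-7α-hydroxylabda-8(17),13-dien-19-oate
Conditions: SeO2 (0.3 equiv), t-BuOOH (5.5 M in decane, 2.5 equiv), CH2Cl2, 0 °C to rt
Reagents that add atoms: tert-butyl hydroperoxide CC(C)(C)OO (oxygen atom, relayed through catalytic selenium dioxide O=[Se]=O)
Why: In this catalytic Riley-type allylic oxidation, the ene reaction at the exocyclic C8=C17 olefin removes the axial 7α-H from the face opposite the 10β-methyl and the [2,3]-sigmatropic shift returns oxygen to that same α face, giving the axial 7α-alcohol (7R) with the methylene restored, while the 13E olefin is deactivated by its allylic C–O bond.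

Step 3
Reactants: 4 methyl (13E)-15-(tert-butyldimethylsilyloxy)-7α-hydroxylabda-8(17),13-dien-19-oate
Product: 6 methyl (13E)-7β-acetoxy-15-(tert-butyldimethylsilyloxy)labda-8(17),13-dien-19-oate, via 7α-oxysulfonium triflate 5 (not isolated)
Conditions: Ph2SO (1.2 equiv), Tf2O (1.1 equiv), CH2Cl2, −78 °C, 15 min; added slowly to 4 + 2,4,6-tri-tert-butylpyrimidine (2.5 equiv), CH2Cl2, −78 °C; then Bu4NOAc/AcOH (1:1, 4 equiv), toluene, −78 to −20 °C
Reagents that add atoms: tetrabutylammonium acetate CC(=O)[O-].CCCC[N+](CCCC)(CCCC)CCCC; in intermediate 5 only: diphenyl sulfoxide O=S(c1ccccc1)c1ccccc1 and triflic anhydride O=S(=O)(OS(=O)(=O)C(F)(F)F)C(F)(F)F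
Why: Proposed new method: stereoinvertive dehydroxy-acetoxylation through an oxysulfonium leaving group; Ph2SO/Tf2O gives the triflyloxysulfonium salt, and the axial 7α-OH attacks sulfur faster than either olefin does at −78 °C under slow addition, giving alkoxysulfonium 5; 5 has no S–CH bond, so no ylide and no Swern-type oxidation can occur, and its triflate counter-ion is inert; the weakly basic, hydrogen-bonded acetate then attacks C7 from the open β side, anti to the axial C–O bond, expels neutral Ph2SO and sets the equatorial 7β-acetate (7S) by SN2 inversion; the closest known reaction types are the Ph2SO/Tf2O dehydrative glycosylation (anomeric OH turned into an oxysulfonium leaving group), the chloride displacement of allylic alkoxysulfonium ions under Corey–Kim conditions and the Mitsunobu inversion, whereas carboxylate displacement of a non-anomeric carbinol oxysulfonium ion with inversion has, to the best of my knowledge, not been described.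

Step 4
Reactants: 6 methyl (13E)-7β-acetoxy-15-(tert-butyldimethylsilyloxy)labda-8(17),13-dien-19-oate
Product: 7 methyl (13E)-7β-acetoxy-15-hydroxylabda-8(17),13-dien-19-oate (target)
Conditions: HF·pyridine, pyridine, THF, 0 °C to rt (plastic vessel)
Reagents that add atoms: none
Why: Fluoride-driven Si–O cleavage under buffered, non-basic conditions leaves the secondary allylic acetate, the hindered methyl ester, both olefins and all stereocentres untouched (silyl ether deprotection).

## Compound list
1 | (+)-isocupressic acid, (13E)-15-hydroxylabda-8(17),13-dien-19-oic acid (4S,5R,9S,10R; 4β-axial CO2H, 5α-H, 9α-H, 10β-CH3) | C=C1CC[C@@H]2[C@](C)(CCC[C@]2(C)C(=O)O)[C@H]1CC/C(C)=C/CO | starting material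
2 | methyl isocupressate, methyl (13E)-15-hydroxylabda-8(17),13-dien-19-oate (4S,5R,9S,10R) | C=C1CC[C@@H]2[C@](C)(CCC[C@]2(C)C(=O)OC)[C@H]1CC/C(C)=C/CO | intermediate
3 | methyl (13E)-15-(tert-butyldimethylsilyloxy)labda-8(17),13-dien-19-oate (4S,5R,9S,10R) | C=C1CC[C@@H]2[C@](C)(CCC[C@]2(C)C(=O)OC)[C@H]1CC/C(C)=C/CO[Si](C)(C)C(C)(C)C | intermediate
4 | methyl (13E)-15-(tert-butyldimethylsilyloxy)-7α-hydroxylabda-8(17),13-dien-19-oate (4S,5R,7R,9R,10R; axial OH) | C=C1[C@H](O)C[C@@H]2[C@](C)(CCC[C@]2(C)C(=O)OC)[C@H]1CC/C(C)=C/CO[Si](C)(C)C(C)(C)C | intermediate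
5 | diphenyl{[(13E)-15-(tert-butyldimethylsilyloxy)-19-methoxy-19-oxolabda-8(17),13-dien-7α-yl]oxy}sulfonium triflate (7R, axial O–S) | C=C1[C@H](O[S+](c3ccccc3)c3ccccc3)C[C@@H]2[C@](C)(CCC[C@]2(C)C(=O)OC)[C@H]1CC/C(C)=C/CO[Si](C)(C)C(C)(C)C.[O-]S(=O)(=O)C(F)(F)F | intermediate
6 | methyl (13E)-7β-acetoxy-15-(tert-butyldimethylsilyloxy)labda-8(17),13-dien-19-oate (4S,5R,7S,9R,10R; equatorial OAc) | C=C1[C@@H](OC(C)=O)C[C@@H]2[C@](C)(CCC[C@]2(C)C(=O)OC)[C@H]1CC/C(C)=C/CO[Si](C)(C)C(C)(C)C | intermediate
7 | methyl (13E)-7β-acetoxy-15-hydroxylabda-8(17),13-dien-19-oate (4S,5R,7S,9R,10R), CNP0329157.1 | C=C1[C@@H](OC(C)=O)C[C@@H]2[C@](C)(CCC[C@]2(C)C(=O)OC)[C@H]1CC/C(C)=C/CO | target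

## Totals and risks
Total step count: 4. Longest linear sequence: 4.

**Risk 1 (step 3, the proposed new reaction).**
- Possible failures:
  - E2 loss of the anti-periplanar 6β-H to give the 6,8(17)-diene.
  - SN2' attack at C17.
  - Base-induced collapse of 5 to the enone.
  - Attack of the sulfonium reagent on the 13E olefin.
- The fallback uses known chemistry, sets out from 4 and comes back at 6. It keeps the C7–O bond made in step 2 and corrects the configuration by redox instead of substitution. Dess–Martin periodinane with NaHCO3 in CH2Cl2 oxidises 4 to the cross-conjugated enone methyl (13E)-15-(tert-butyldimethylsilyloxy)-7-oxolabda-8(17),13-dien-19-oate F1. Luche reduction (NaBH4, CeCl3·7H2O, MeOH, −78 °C) delivers hydride axially from the α face and gives the equatorial alcohol methyl (13E)-15-(tert-butyldimethylsilyloxy)-7β-hydroxylabda-8(17),13-dien-19-oate F2. Ac2O, DMAP and pyridine then give 6.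

**Risk 2 (step 2).**
- Possible failures: competing oxidation at C12 or C16 of the side-chain olefin, and over-oxidation.
- The fallback sets out from 2 (step 1 is stopped after the methylation and 2 is isolated) and comes back at 7. The side-chain olefin is switched off by oxidation level instead of by a protecting group. MnO2 in CH2Cl2 gives the enal methyl (13E)-15-oxolabda-8(17),13-dien-19-oate F3, whose electron-poor olefin is inert to SeO2. SeO2/t-BuOOH as in step 2 gives methyl (13E)-7α-hydroxy-15-oxolabda-8(17),13-dien-19-oate F4. Mitsunobu inversion (PPh3, DIAD, AcOH, toluene, 0 °C) gives methyl (13E)-7β-acetoxy-15-oxolabda-8(17),13-dien-19-oate F5. A 1,2-selective Luche reduction of the enal (NaBH4, CeCl3·7H2O, MeOH, −20 °C) gives 7 without touching the acetate or the ester.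

**Risk 3 (step 4).**
- Possible failure: acid- or fluoride-induced erosion or allylic shift of the C7 acetate during desilylation.
- The fallback sets out from 4 and comes back at 7, and the silyl group is removed before any acetate is present. HF·pyridine on 4 gives the diol methyl (13E)-7α,15-dihydroxylabda-8(17),13-dien-19-oate F6. A double Mitsunobu reaction (PPh3, DIAD, AcOH, 3 equiv each, toluene) esterifies C15 and inverts C7, giving methyl (13E)-7β,15-diacetoxylabda-8(17),13-dien-19-oate F7. Immobilised Candida antarctica lipase B with MeOH in MTBE at 30 °C methanolyses only the unhindered primary acetate and gives 7.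

## Further compounds
F1 | step 3 | methyl (13E)-15-(tert-butyldimethylsilyloxy)-7-oxolabda-8(17),13-dien-19-oate | C=C1C(=O)C[C@@H]2[C@](C)(CCC[C@]2(C)C(=O)OC)[C@H]1CC/C(C)=C/CO[Si](C)(C)C(C)(C)C
F2 | step 3 | methyl (13E)-15-(tert-butyldimethylsilyloxy)-7β-hydroxylabda-8(17),13-dien-19-oate | C=C1[C@@H](O)C[C@@H]2[C@](C)(CCC[C@]2(C)C(=O)OC)[C@H]1CC/C(C)=C/CO[Si](C)(C)C(C)(C)C
F3 | step 2 | methyl (13E)-15-oxolabda-8(17),13-dien-19-oate | C=C1CC[C@@H]2[C@](C)(CCC[C@]2(C)C(=O)OC)[C@H]1CC/C(C)=C/C=O
F4 | step 2 | methyl (13E)-7α-hydroxy-15-oxolabda-8(17),13-dien-19-oate | C=C1[C@H](O)C[C@@H]2[C@](C)(CCC[C@]2(C)C(=O)OC)[C@H]1CC/C(C)=C/C=O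
F5 | step 2 | methyl (13E)-7β-acetoxy-15-oxolabda-8(17),13-dien-19-oate | C=C1[C@@H](OC(C)=O)C[C@@H]2[C@](C)(CCC[C@]2(C)C(=O)OC)[C@H]1CC/C(C)=C/C=O
F6 | step 4 | methyl (13E)-7α,15-dihydroxylabda-8(17),13-dien-19-oate | C=C1[C@H](O)C[C@@H]2[C@](C)(CCC[C@]2(C)C(=O)OC)[C@H]1CC/C(C)=C/CO
F7 | step 4 | methyl (13E)-7β,15-diacetoxylabda-8(17),13-dien-19-oate | C=C1[C@@H](OC(C)=O)C[C@@H]2[C@](C)(CCC[C@]2(C)C(=O)OC)[C@H]1CC/C(C)=C/COC(C)=O
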